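**Plan**
- Retrosynthesis: the lactone O1–C2 bond is opened to a phenol and a dimethylamide, the C8–acyl bond is cut (Friedel–Crafts), C4–H is traced back to C4–B, and the key step cuts C4–C4a and C3–C2 together.
- Enabling feature: C4 is a benzylic carbon bearing ring A (through C4a), the phenyl group and the C3–C2(=O) arm. This is the pattern left when ring A moves from boron to the α-carbon of a 1-phenylvinylboron while the terminal carbon gains an acyl group.
- Forward: lithiated 1,3,5-trimethoxybenzene and 1-phenylvinyl pinacol boronate give a borate; conjunctive coupling with dimethylcarbamoyl chloride joins ring A, C4, C3 and C2; boron is replaced by hydrogen; ring A is acylated at the future C8.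
- Only the two ethers ortho to the new ketone are then cleaved, so the lactone (the one ring formed) can close only on the oxygen between side chain and ketone; the last two methyl ethers go at the end.
- Stereochemistry: (R)-C4 is set in the key step by the chiral bisphosphine on palladium and kept by a retentive protodeboronation. Carrying the phenyl group on the alkenylboron avoids a later cross-coupling at a hindered benzylic C–B bond β to a coordinating amide.

Key step: step 2

Assumption: the ligand antipode that delivers the (R)-boronate 6 is written as (Sp,Sp)-MandyPhos, 2,2′-bis[α-(dimethylamino)benzyl]-1,1′-bis(diphenylphosphino)ferrocene, C52H50FeN2P2. If the sense of induction on this α-aryl alkenylborate is the opposite, the (Rp,Rp) ligand is used and nothing else changes.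

**Step 1**
Reactants: 1 1,3,5-trimethoxybenzene; 2 1-phenylvinylboronic acid pinacol ester
Product: 4 lithium (pinacolato)(1-phenylethenyl)(2,4,6-trimethoxyphenyl)borate, via 2,4,6-trimethoxyphenyllithium 3 (not isolated)
Conditions: n-BuLi (0.98 equiv), THF, 0 °C to rt; then 2, −78 °C to rt; evaporate, use crude
Reagents that add atoms: n-butyllithium, [Li]CCCC
Why: Directed ortho-lithiation puts lithium between two methoxy groups (all three ring C–H positions of 1 are equivalent), and the aryllithium adds to the empty orbital on boron of 2 to give the tetracoordinate ate complex; n-BuLi is kept slightly short so that no butyl borate forms.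

**Step 2**
Reactants: 4 lithium (pinacolato)(1-phenylethenyl)(2,4,6-trimethoxyphenyl)borate; 5 dimethylcarbamoyl chloride
Product: 6 (R)-N,N-dimethyl-3-phenyl-3-(4,4,5,5-tetramethyl-1,3,2-dioxaborolan-2-yl)-3-(2,4,6-trimethoxyphenyl)propanamide
Conditions: Pd(OAc)2 (3 mol %), (Sp,Sp)-MandyPhos C52H50FeN2P2 (3.6 mol %), KOTf (2 equiv), THF, 60 °C
Reagents that add atoms: none
Why: Zerovalent palladium inserts into the C–Cl bond of 5, KOTf removes the chloride, and the cationic carbamoylpalladium binds the alkene of 4; this triggers the 1,2-metallate shift in which ring A leaves boron for the α-carbon (C4–C4a) anti to palladium while palladium takes the terminal carbon, and reductive elimination then forms C3–C2 and returns zerovalent palladium. The closest known reaction type is the enantioselective palladium/MandyPhos conjunctive cross-coupling of α-substituted alkenylboron ate complexes with carbamoyl chlorides, which gives tertiary β-boryl amides. No ring closes in this step. The new stereocenter C4 is under catalyst control: the chiral bisphosphine decides which face of the 1,1-disubstituted alkene palladium occupies, and the anti migration turns that choice into the (R) configuration. The step needs conjunctive coupling to win over direct transfer of ring A from boron to palladium and over β-hydride elimination; the electron-rich, di-ortho-substituted ring should migrate readily but transmetallate slowly, and the alkylpalladium sits next to a fully substituted carbon with no β-hydrogen.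

**Step 3**
Reactants: 6 (R)-N,N-dimethyl-3-phenyl-3-(4,4,5,5-tetramethyl-1,3,2-dioxaborolan-2-yl)-3-(2,4,6-trimethoxyphenyl)propanamide
Product: 7 (R)-N,N-dimethyl-3-phenyl-3-(2,4,6-trimethoxyphenyl)propanamide
Conditions: CsF (1.5 equiv), H2O (1.1 equiv), 1,4-dioxane, 45 °C
Reagents that add atoms: none
Why: Stereoretentive protodeboronation of a tertiary diarylalkyl pinacol boronate: fluoride forms the boron ate complex and water protonates the C–B bond from the front, so hydrogen takes the place of boron at C4 with retention and the (R) centre from step 2 is kept.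

**Step 4**
Reactants: 7 (R)-N,N-dimethyl-3-phenyl-3-(2,4,6-trimethoxyphenyl)propanamide; 8 3-(4-methoxyphenyl)propanoic acid
Product: 10 (R)-N,N-dimethyl-3-phenyl-3-{2,4,6-trimethoxy-3-[3-(4-methoxyphenyl)propanoyl]phenyl}propanamide, via acyl trifluoroacetate 9 (not isolated)
Conditions: 8 and TFAA (1.2 equiv each, premixed), cat. H3PO4, CH2Cl2, 0 °C to rt
Reagents that add atoms: trifluoroacetic anhydride, O=C(OC(=O)C(F)(F)F)C(F)(F)F (its trifluoroacetyl group is held only by 9 and leaves again as trifluoroacetic acid)
Why: Friedel–Crafts acylation through the mixed anhydride: the only open positions of ring A are two equivalent carbons activated by three methoxy groups, far more nucleophilic than the phenyl and anisyl rings, and the first acyl group deactivates the ring against a second.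

**Step 5**
Reactants: 10 (R)-N,N-dimethyl-3-phenyl-3-{2,4,6-trimethoxy-3-[3-(4-methoxyphenyl)propanoyl]phenyl}propanamide
Product: 11 (R)-3-{2,4-dihydroxy-6-methoxy-3-[3-(4-methoxyphenyl)propanoyl]phenyl}-N,N-dimethyl-3-phenylpropanamide
Conditions: BCl3 (5 equiv), CH2Cl2, −78 °C to rt; then MeOH, H2O
Reagents that add atoms: none
Why: Chelation-controlled ether cleavage: BCl3 bound to the ketone oxygen should cleave only the two methoxy groups ortho to the carbonyl, leaving the methoxy group para to the ketone (the future C5 oxygen) and the anisole ether, so the only free phenol next to the side chain is the one that must become O1.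

**Step 6**
Reactants: 11 (R)-3-{2,4-dihydroxy-6-methoxy-3-[3-(4-methoxyphenyl)propanoyl]phenyl}-N,N-dimethyl-3-phenylpropanamide
Product: 12 (R)-7-hydroxy-5-methoxy-8-[3-(4-methoxyphenyl)propanoyl]-4-phenylchroman-2-one
Conditions: TsOH·H2O (1.5 equiv), PhMe, 90 °C
Reagents that add atoms: none
Why: Acid-catalysed lactonisation (6-exo-trig acyl transfer from the protonated amide to the phenol, helped by the ortho substituents and the C4 phenyl group that hold the chain over the phenol) can only involve the hydroxyl between side chain and ketone, because the other free hydroxyl is para to the chain and the remaining ortho oxygen is still a methyl ether.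

**Step 7**
Reactants: 12 (R)-7-hydroxy-5-methoxy-8-[3-(4-methoxyphenyl)propanoyl]-4-phenylchroman-2-one
Product: 13 (R)-5,7-dihydroxy-8-[3-(4-hydroxyphenyl)propanoyl]-4-phenylchroman-2-one
Conditions: BBr3 (6 equiv), CH2Cl2, −78 °C to rt; then ice/H2O
Reagents that add atoms: none
Why: BBr3 demethylation of aryl methyl ethers: the two remaining ethers are cleaved through their boron-bound oxonium ions while the aryl lactone and the ketone only coordinate, and C4 is neither enolisable nor ionisable under these conditions.

**Compound list**
1 | 1,3,5-trimethoxybenzene | COc1cc(OC)cc(OC)c1 | starting material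
2 | 1-phenylvinylboronic acid pinacol ester (4,4,5,5-tetramethyl-2-(1-phenylethenyl)-1,3,2-dioxaborolane) | C=C(c1ccccc1)B1OC(C)(C)C(C)(C)O1 | starting material
3 | 2,4,6-trimethoxyphenyllithium | [Li]c1c(OC)cc(OC)cc1OC | intermediate
4 | lithium (pinacolato)(1-phenylethenyl)(2,4,6-trimethoxyphenyl)borate | [Li+].C=C(c1ccccc1)[B-]1(c2c(OC)cc(OC)cc2OC)OC(C)(C)C(C)(C)O1 | intermediate
5 | dimethylcarbamoyl chloride | CN(C)C(=O)Cl | starting material
6 | (R)-N,N-dimethyl-3-phenyl-3-(4,4,5,5-tetramethyl-1,3,2-dioxaborolan-2-yl)-3-(2,4,6-trimethoxyphenyl)propanamide | CN(C)C(=O)C[C@](B1OC(C)(C)C(C)(C)O1)(c1ccccc1)c1c(OC)cc(OC)cc1OC | intermediate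
7 | (R)-N,N-dimethyl-3-phenyl-3-(2,4,6-trimethoxyphenyl)propanamide | CN(C)C(=O)C[C@H](c1ccccc1)c1c(OC)cc(OC)cc1OC | intermediate
8 | 3-(4-methoxyphenyl)propanoic acid | COc1ccc(CCC(=O)O)cc1 | starting material
9 | 3-(4-methoxyphenyl)propanoic trifluoroacetic anhydride (acyl trifluoroacetate) | COc1ccc(CCC(=O)OC(=O)C(F)(F)F)cc1 | intermediate
10 | (R)-N,N-dimethyl-3-phenyl-3-{2,4,6-trimethoxy-3-[3-(4-methoxyphenyl)propanoyl]phenyl}propanamide | CN(C)C(=O)C[C@H](c1ccccc1)c1c(OC)cc(OC)c(C(=O)CCc2ccc(OC)cc2)c1OC | intermediate
11 | (R)-3-{2,4-dihydroxy-6-methoxy-3-[3-(4-methoxyphenyl)propanoyl]phenyl}-N,N-dimethyl-3-phenylpropanamide | CN(C)C(=O)C[C@H](c1ccccc1)c1c(OC)cc(O)c(C(=O)CCc2ccc(OC)cc2)c1O | intermediate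
12 | (R)-7-hydroxy-5-methoxy-8-[3-(4-methoxyphenyl)propanoyl]-4-phenylchroman-2-one | O=C1C[C@H](c2ccccc2)c2c(OC)cc(O)c(C(=O)CCc3ccc(OC)cc3)c2O1 | intermediate
13 | (R)-5,7-dihydroxy-8-[3-(4-hydroxyphenyl)propanoyl]-4-phenylchroman-2-one (CNP0246155.1) | O=C1C[C@H](c2ccccc2)c2c(O)cc(O)c(C(=O)CCc3ccc(O)cc3)c2O1 | target

**Step count**
Total steps: 7. Longest linear sequence: 7 steps (1 to 13); 2, 5 and 8 are bought.

**Steps most likely to fail**

Step 2. The metallate shift may be slowed by crowding at the α-carbon (a di-ortho-substituted migrating ring meeting an α-phenyl group), so that direct aryl transfer to palladium or loss of boron takes over, or the two alkene faces may be poorly distinguished. The fallback sets out from aryllithium 3 (made from 1 as in step 1) and uses an oxazolidinone auxiliary in place of the catalyst. Compound 3 is transmetallated with MgBr2·OEt2 and CuBr·SMe2 in THF and added at −40 °C to commercially available (R)-3-cinnamoyl-4-phenyloxazolidin-2-one. The 4-phenyl group shields one face of the chelated s-cis enoyl imide, and the conjugate addition should give (R)-4-phenyl-3-[(R)-3-phenyl-3-(2,4,6-trimethoxyphenyl)propanoyl]oxazolidin-2-one F1. Aminolysis of the imide with Me2NH·HCl and AlMe3 in CH2Cl2 releases the auxiliary and rejoins the route at 7, so that steps 2 and 3 are bypassed.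

Step 6. The protonated tertiary amide may be too weak an acylating agent for the hindered, hydrogen-bonded phenol, and forcing the acid and temperature could start to erode C4. The fallback sets out from 11 and activates the amide as an electrophile instead. O-Methylation with Me3OBF4 in CH2Cl2 should give [(R)-3-{2,4-dihydroxy-6-methoxy-3-[3-(4-methoxyphenyl)propanoyl]phenyl}-1-methoxy-3-phenylpropylidene]dimethylammonium tetrafluoroborate F2. On stirring with aqueous NaHCO3 in THF the neighbouring phenol displaces methanol, and the cyclic iminium ether is hydrolysed to the lactone, which rejoins the route at 12.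

Step 5. Ether cleavage may spread to the methoxy group para to the ketone; the lactone could then close on either side of ring A and the regiochemistry would be lost. The fallback sets out from 7 and closes the lactone while ring A is still symmetric. BBr3 in CH2Cl2 removes all three methyl ethers, and warming the crude triphenol amide in AcOH with aqueous HBr closes the lactone; either ortho hydroxyl gives the same compound, (R)-5,7-dihydroxy-4-phenylchroman-2-one F3. C-Acylation of F3 with 3-(4-hydroxyphenyl)propanoic acid in BF3·OEt2 at 70 °C (Friedel–Crafts acylation of a phloroglucinol nucleus) should give 13 together with (R)-5,7-dihydroxy-6-[3-(4-hydroxyphenyl)propanoyl]-4-phenylchroman-2-one F4, to be removed by chromatography. The route is rejoined at 13.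

**Further compounds**
F1 | step 2 | (R)-4-phenyl-3-[(R)-3-phenyl-3-(2,4,6-trimethoxyphenyl)propanoyl]oxazolidin-2-one | O=C1OC[C@@H](c2ccccc2)N1C(=O)C[C@H](c1ccccc1)c1c(OC)cc(OC)cc1OC
F2 | step 6 | [(R)-3-{2,4-dihydroxy-6-methoxy-3-[3-(4-methoxyphenyl)propanoyl]phenyl}-1-methoxy-3-phenylpropylidene]dimethylammonium tetrafluoroborate | COC(=[N+](C)C)C[C@H](c1ccccc1)c1c(OC)cc(O)c(C(=O)CCc2ccc(OC)cc2)c1O.F[B-](F)(F)F
F3 | step 5 | (R)-5,7-dihydroxy-4-phenylchroman-2-one | O=C1C[C@H](c2ccccc2)c2c(O)cc(O)cc2O1
F4 | step 5 | (R)-5,7-dihydroxy-6-[3-(4-hydroxyphenyl)propanoyl]-4-phenylchroman-2-one | O=C1C[C@H](c2ccccc2)c2c(O)c(C(=O)CCc3ccc(O)cc3)c(O)cc2O1
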